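**Plan**

- Retrosynthesis: the two methoxymethyl (MOM) ethers on ring B come off last. Ring A is then cut at C7–C8 and C5–C6, which releases an acetyl unit (C6, C7) and a 4-pyranone-3-carboxylate carrying the 1,1-dimethylallyl group on an sp3 methylene (future C8).
- Enabling feature: ring A (C4a, C5, C6, C7, C8, C8a) bears oxygen on C5, C7 and C8a, the pattern of a triketide. The unit C8a–O1–C2=C3–C4(=O) of ring C is a 4-pyranone, the cyclic enol ether of a 1,3,5-tricarbonyl chain, so the pyranone can act as a masked polyketide onto which ring A is folded.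
- The pyranone is cut at O1–C2 and C2–C3 (chromone numbering; C2 comes from an amide acetal). The diacylacetate is cut between the β-keto ester α-carbon and the 3,3-dimethylpent-4-enoyl group, and the β-keto ester at its malonate-derived C–C bond.
- Forward: ring B is present from the start (2,4-dihydroxyphenylacetic acid). The chain grows acid → β-keto ester → diacylacetate, ring C closes first as the pyranone, ring A is annulated onto it, and deprotection ends the route.
- Stereochemistry: the target has no stereocentre and no stereogenic double bond, so nothing needs to be controlled.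

Key step: step 7

Remark: the 2-acyl-β-keto ester 8 and related compounds are drawn as keto tautomers although they should exist largely as chelated enols; the enamine geometry of 9 and the transient stereocentre of 12 are left undefined because both disappear.

**Route**

Step 1
Reactants: 1 2,4-dihydroxyphenylacetic acid
Product: 2 methoxymethyl 2-[2,4-bis(methoxymethoxy)phenyl]acetate
Conditions: MOMCl (3.6 equiv), i-Pr2NEt (4.5 equiv), CH2Cl2, 0 °C to rt
Reagents that add atoms: chloromethyl methyl ether, COCCl
Why: O-alkylation (Williamson type) of both phenols and the carboxylate by the reactive α-chloro ether under amine base; exhaustive alkylation needs no selectivity and prevents lactonisation to the benzofuranone.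

Step 2
Reactants: 2 methoxymethyl 2-[2,4-bis(methoxymethoxy)phenyl]acetate
Product: 3 2-[2,4-bis(methoxymethoxy)phenyl]acetic acid
Conditions: LiOH·H2O (2 equiv), THF/MeOH/H2O, rt; then 1 M HCl to pH 4, 0 °C
Reagents that add atoms: lithium hydroxide, [Li+].[OH-]
Why: saponification of the acetal ester, which should be far faster than any attack on the aryl MOM ethers; these are stable to base and to brief cold acidification to pH 4.

Step 3
Reactants: 3 2-[2,4-bis(methoxymethoxy)phenyl]acetic acid
Product: 5 methyl 4-[2,4-bis(methoxymethoxy)phenyl]-3-oxobutanoate, via acyl imidazolide 4 (not isolated)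
Conditions: CDI (1.1 equiv), THF, rt; then KO2CCH2CO2Me, MgCl2, Et3N, THF/MeCN, rt to 40 °C; cold 1 M HCl to pH 4
Reagents that add atoms: potassium methyl malonate, COC(=O)CC(=O)[O-].[K+]
Why: Masamune–Brooks homologation, in which the acyl imidazolide acylates the magnesium enolate of the malonate half ester and the adduct decarboxylates to the β-keto ester; the medium stays neutral to weakly basic, which suits the MOM ethers.

Step 4
Reactants: 6 3,3-dimethylpent-4-enoic acid
Product: 7 3,3-dimethylpent-4-enoyl chloride
Conditions: (COCl)2 (1.2 equiv), DMF (cat.), CH2Cl2, 0 °C to rt; volatiles removed, used crude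
Reagents that add atoms: oxalyl chloride, O=C(Cl)C(=O)Cl
Why: standard acid chloride formation through the chloroiminium (Vilsmeier-type) species; the isolated vinyl group and the neopentyl-like methylene are inert under these conditions.

Step 5
Reactants: 5 methyl 4-[2,4-bis(methoxymethoxy)phenyl]-3-oxobutanoate; 7 3,3-dimethylpent-4-enoyl chloride
Product: 8 methyl 2-{[2,4-bis(methoxymethoxy)phenyl]acetyl}-5,5-dimethyl-3-oxohept-6-enoate
Conditions: MgCl2 (1.1 equiv), pyridine (2.2 equiv), CH2Cl2, 0 °C; then 7 (1.1 equiv), 0 °C to rt; cold aq citric acid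
Reagents that add atoms: none
Why: magnesium-mediated C-acylation of a β-keto ester (Rathke conditions); the chelated enolate should react on carbon and the product is held as its magnesium chelate, which prevents a second acylation.

Step 6
Reactants: 8 methyl 2-{[2,4-bis(methoxymethoxy)phenyl]acetyl}-5,5-dimethyl-3-oxohept-6-enoate
Product: 10 methyl 5-[2,4-bis(methoxymethoxy)phenyl]-2-(2,2-dimethylbut-3-en-1-yl)-4-oxo-4H-pyran-3-carboxylate, via enaminone 9 (not isolated)
Conditions: Me2NCH(OMe)2 (1.5 equiv), PhMe, 70 °C; then AcOH (2 equiv), 80 °C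
Reagents that add atoms: N,N-dimethylformamide dimethyl acetal, COC(OC)N(C)C
Why: enaminone route to 4-pyranones, known for 2-acyl-1,3-dicarbonyl compounds: the amide acetal should condense at the benzylic methylene (the central carbon is blocked and the other methylene is neopentyl-like), and the enol oxygen of the neighbouring ketone then closes the ring by addition–elimination with loss of dimethylamine.

Step 7
Reactants: 10 methyl 5-[2,4-bis(methoxymethoxy)phenyl]-2-(2,2-dimethylbut-3-en-1-yl)-4-oxo-4H-pyran-3-carboxylate; 11 1-acetylimidazole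
Product: 13 3-[2,4-bis(methoxymethoxy)phenyl]-5,7-dihydroxy-8-(2-methylbut-3-en-2-yl)-4H-chromen-4-one, via methyl ketone 12 (not isolated)
Conditions: LiN(i-Pr)2 (1.1 equiv), THF, −78 °C; 11 (1.3 equiv), −78 to −30 °C; LiN(i-Pr)2 (2.5 equiv), −78 to 0 °C; AcOH quench
Reagents that add atoms: none
Why: Proposed new method: LiN(i-Pr)2 should remove a proton from the C2 methylene of the pyranone (future C8), the vinylogous α-position of both the ring ketone and the ester; the lithium dienolate is acetylated on that carbon by 11 to give ketone 12 (C7–C8), and the second charge of base forms the methyl ketone enolate (C6), which attacks the neighbouring ester with loss of methoxide (C5–C6), after which the cyclohexenedione tautomerises to the aromatic 5,7-diol. The closest known reactions are the tandem Claisen–Dieckmann and Michael–Dieckmann (Staunton–Weinreb type) annulations of lithiated ortho-toluates and the base-mediated Claisen cyclisation of pyranone-masked β-polyketones; new is a 4-pyranone-3-carboxylate as the toluate surrogate with its lateral carbanion next to a quaternary carbon. Ring A closes in a 6-exo-trig Dieckmann mode, and only the ester can be reached, because the ring ketone lies across the planar pyranone from the side chain. No stereocentre results, since C8 of 12 is stereogenic only in passing and ends as an aromatic carbon. The step needs carbon acylation at the hindered methylene and not reaction at the ring C–H next to oxygen (future C2) or on oxygen: the doubly vinylogous C–H is the most acidic one in 10, the hindered amide base does not add to the electrophilic ring position, an acylimidazole favours carbon with lithium enolates, and the released imidazolide deprotonates 12 so that no dienolate is spent as a base. Because O1 is already part of the pyranone, the fold cannot close through the C5 oxygen, and the 1,1-dimethylallyl group enters on an sp3 carbon and not by substitution on a crowded arene.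

Step 8
Reactants: 13 3-[2,4-bis(methoxymethoxy)phenyl]-5,7-dihydroxy-8-(2-methylbut-3-en-2-yl)-4H-chromen-4-one
Product: 14 3-(2,4-dihydroxyphenyl)-5,7-dihydroxy-8-(2-methylbut-3-en-2-yl)-4H-chromen-4-one
Conditions: HCl (1.25 M in MeOH), MeOH/THF, 0 °C to rt
Reagents that add atoms: none
Why: acid-catalysed acetal exchange with methanol (MOM cleavage); the monosubstituted vinyl group next to a quaternary carbon would have to form a secondary, neopentyl-type cation to add the C7 hydroxyl, so it is expected to survive dilute acid at room temperature.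

**Compound list**

1 | 2,4-dihydroxyphenylacetic acid | O=C(O)Cc1ccc(O)cc1O | starting material
2 | methoxymethyl 2-[2,4-bis(methoxymethoxy)phenyl]acetate | COCOC(=O)Cc1ccc(OCOC)cc1OCOC | intermediate
3 | 2-[2,4-bis(methoxymethoxy)phenyl]acetic acid | O=C(O)Cc1ccc(OCOC)cc1OCOC | intermediate
4 | 1-{[2,4-bis(methoxymethoxy)phenyl]acetyl}-1H-imidazole (not isolated) | O=C(Cc1ccc(OCOC)cc1OCOC)n1ccnc1 | intermediate
5 | methyl 4-[2,4-bis(methoxymethoxy)phenyl]-3-oxobutanoate | COC(=O)CC(=O)Cc1ccc(OCOC)cc1OCOC | intermediate
6 | 3,3-dimethylpent-4-enoic acid | C=CC(C)(C)CC(=O)O | starting material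
7 | 3,3-dimethylpent-4-enoyl chloride | C=CC(C)(C)CC(=O)Cl | intermediate
8 | methyl 2-{[2,4-bis(methoxymethoxy)phenyl]acetyl}-5,5-dimethyl-3-oxohept-6-enoate (keto form drawn) | C=CC(C)(C)CC(=O)C(C(=O)OC)C(=O)Cc1ccc(OCOC)cc1OCOC | intermediate
9 | methyl 2-{2-[2,4-bis(methoxymethoxy)phenyl]-3-(dimethylamino)prop-2-enoyl}-5,5-dimethyl-3-oxohept-6-enoate (not isolated; enamine geometry undefined) | C=CC(C)(C)CC(=O)C(C(=O)OC)C(=O)C(=CN(C)C)c1ccc(OCOC)cc1OCOC | intermediate
10 | methyl 5-[2,4-bis(methoxymethoxy)phenyl]-2-(2,2-dimethylbut-3-en-1-yl)-4-oxo-4H-pyran-3-carboxylate | C=CC(C)(C)Cc1occ(-c2ccc(OCOC)cc2OCOC)c(=O)c1C(=O)OC | intermediate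
11 | 1-acetylimidazole | CC(=O)n1ccnc1 | starting material
12 | methyl 5-[2,4-bis(methoxymethoxy)phenyl]-2-(4,4-dimethyl-2-oxohex-5-en-3-yl)-4-oxo-4H-pyran-3-carboxylate (not isolated; racemic, present as its lithium enolate) | C=CC(C)(C)C(C(C)=O)c1occ(-c2ccc(OCOC)cc2OCOC)c(=O)c1C(=O)OC | intermediate
13 | 3-[2,4-bis(methoxymethoxy)phenyl]-5,7-dihydroxy-8-(2-methylbut-3-en-2-yl)-4H-chromen-4-one | C=CC(C)(C)c1c(O)cc(O)c2c(=O)c(-c3ccc(OCOC)cc3OCOC)coc12 | intermediate
14 | 3-(2,4-dihydroxyphenyl)-5,7-dihydroxy-8-(2-methylbut-3-en-2-yl)-4H-chromen-4-one | C=CC(C)(C)c1c(O)cc(O)c2c(=O)c(-c3ccc(O)cc3O)coc12 | target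

**Step count**

Total: 8 steps. Longest linear sequence: 7 steps (steps 1, 2, 3, 5, 6, 7, 8; step 4 prepares the acid chloride on a side branch).

**Steps most likely to fail**

Step 7. Carbon acylation of the dienolate may be slow because the reacting carbon sits next to a quaternary centre. Acylation on oxygen or proton transfer from the acetyl donor to the dienolate could then take over, and the cascade would stall before ring closure. The fallback reverses the order of the two bond formations and makes each by a known reaction, so that the hindered C7–C8 bond forms intramolecularly. It sets out from 10. The methyl ester is cleaved with Me3SnOH (1,2-dichloroethane, 70 °C; dilute HCl wash) to 5-[2,4-bis(methoxymethoxy)phenyl]-2-(2,2-dimethylbut-3-en-1-yl)-4-oxo-4H-pyran-3-carboxylic acid F1. CDI converts this into the acyl imidazolide 1-{5-[2,4-bis(methoxymethoxy)phenyl]-2-(2,2-dimethylbut-3-en-1-yl)-4-oxo-4H-pyran-3-carbonyl}-1H-imidazole F2, which is homologated with KO2CCH2CO2Me, MgCl2 and Et3N (Masamune–Brooks, C5–C6) to methyl 3-{5-[2,4-bis(methoxymethoxy)phenyl]-2-(2,2-dimethylbut-3-en-1-yl)-4-oxo-4H-pyran-3-yl}-3-oxopropanoate F3. LiN(SiMe3)2 (3 equiv, THF, −78 °C to rt; AcOH quench) should then form the dianion, whose pyranone methylene closes onto the terminal ester (C7–C8). This is a Claisen cyclisation of the kind known for β-polyketo esters that give phloroglucinol rings. The route is rejoined at 13.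

Step 6. The amide acetal may react at the wrong site, by O-methylation of the acidic enol or at the neopentyl methylene, or an acyl group may be lost by retro-Claisen cleavage on heating. The fallback replaces the neutral condensation by a dianion formylation. It sets out from 8. LiN(i-Pr)2 (2.2 equiv, THF, −78 °C) deprotonates the central carbon and then the benzylic methylene, and ethyl formate gives methyl 2-{2-[2,4-bis(methoxymethoxy)phenyl]-3-oxopropanoyl}-5,5-dimethyl-3-oxohept-6-enoate F4 (hydroxymethylene tautomer expected; AcOH quench). Cyclodehydration with catalytic pyridinium p-toluenesulfonate in PhMe at 50 °C, the classical closure of a 1,3,5-tricarbonyl unit to a 4-pyranone, returns to the route at 10.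

Step 8. Under acid the C7 hydroxyl may add to the neighbouring vinyl group and close a trimethyldihydrofuran ring in competition with acetal cleavage. The fallback blocks the participating phenol before the MOM groups are removed and avoids protic acid. It sets out from 13. Ac2O, pyridine and DMAP (cat.) give 3-[2,4-bis(methoxymethoxy)phenyl]-8-(2-methylbut-3-en-2-yl)-4-oxo-4H-chromene-5,7-diyl diacetate F5. Me3SiBr (CH2Cl2, −30 °C; aq NaHCO3 work-up) cleaves the MOM ethers to 3-(2,4-dihydroxyphenyl)-8-(2-methylbut-3-en-2-yl)-4-oxo-4H-chromene-5,7-diyl diacetate F6. K2CO3 (cat.) in MeOH at 0 °C removes the acetates by transesterification and returns to the route at 14.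

**Further compounds**

F1 | step 7 | 5-[2,4-bis(methoxymethoxy)phenyl]-2-(2,2-dimethylbut-3-en-1-yl)-4-oxo-4H-pyran-3-carboxylic acid | C=CC(C)(C)Cc1occ(-c2ccc(OCOC)cc2OCOC)c(=O)c1C(=O)O
F2 | step 7 | 1-{5-[2,4-bis(methoxymethoxy)phenyl]-2-(2,2-dimethylbut-3-en-1-yl)-4-oxo-4H-pyran-3-carbonyl}-1H-imidazole | C=CC(C)(C)Cc1occ(-c2ccc(OCOC)cc2OCOC)c(=O)c1C(=O)n1ccnc1
F3 | step 7 | methyl 3-{5-[2,4-bis(methoxymethoxy)phenyl]-2-(2,2-dimethylbut-3-en-1-yl)-4-oxo-4H-pyran-3-yl}-3-oxopropanoate | C=CC(C)(C)Cc1occ(-c2ccc(OCOC)cc2OCOC)c(=O)c1C(=O)CC(=O)OC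
F4 | step 6 | methyl 2-{2-[2,4-bis(methoxymethoxy)phenyl]-3-oxopropanoyl}-5,5-dimethyl-3-oxohept-6-enoate | C=CC(C)(C)CC(=O)C(C(=O)OC)C(=O)C(C=O)c1ccc(OCOC)cc1OCOC
F5 | step 8 | 3-[2,4-bis(methoxymethoxy)phenyl]-8-(2-methylbut-3-en-2-yl)-4-oxo-4H-chromene-5,7-diyl diacetate | C=CC(C)(C)c1c(OC(C)=O)cc(OC(C)=O)c2c(=O)c(-c3ccc(OCOC)cc3OCOC)coc12
F6 | step 8 | 3-(2,4-dihydroxyphenyl)-8-(2-methylbut-3-en-2-yl)-4-oxo-4H-chromene-5,7-diyl diacetate | C=CC(C)(C)c1c(OC(C)=O)cc(OC(C)=O)c2c(=O)c(-c3ccc(O)cc3O)coc12
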